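**Retrosynthetic overview** (bicycle locants: O1, C2, C3, C3a, C4–C7, C7a of the hexahydro-1-benzofuran; chain locants are the carotenoid ones)
1. The polyene is cut at C11=C12 (Wittig) into C15 phosphonium salt 21 (bicycle plus three chain carbons) and C15 aldehyde ester 26, made from the commercial C10 dialdehyde 25 and a C5 phosphonate; the terminal aldehyde is released last from the ester.
2. The C2–side-chain bond comes from alkenyl transfer from trifluoroborate 16 to the oxocarbenium ion of lactol acetate 12; this step sets C2.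
3. Both rings form in one operation: butenolide 10 from the open-chain hydroxy keto ynoate 8 with SmI2. The six-membered carbocycle closes first (C3a–C7a, ketyl carbon to ynoate β-carbon) and the five-membered oxygen ring second (O1–C2, lactonisation).
4. Enabling feature: in the ring O1–C7a(CH3)–C3a=C3–C2, with C2 at the lactone level, C7a and C3a are the carbonyl carbon of a methyl ketone and the β-carbon of a ynoate, two acceptor carbons that a ketyl (polarity reversal) can join. The C6 hydroxyl is 1,3 to the C7a oxygen on the six-membered ring, so one samarium ion can bridge both and fix C7a; the gem-dimethyl carbon C4 favours closure.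
5. 8 comes in four steps from 2,2-dimethylpent-4-enal 1 (alkyne homologation, carboxylation, ozonolysis, catalytic asymmetric acetone aldol that sets C6).

Key step: step 5

Assumption: the sense of induction in step 4 is assigned by analogy (the ligand antipode is used if the 6S alcohol should result), and double-bond isomers from the olefinations are taken to equilibrate to the all-E polyene on gentle warming, as is usual for carotenoids.

**Route**

Step 1
Reactants: 1 2,2-dimethylpent-4-enal
Product: 2 3,3-dimethylhex-5-en-1-yne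
Conditions: dimethyl (1-diazo-2-oxopropyl)phosphonate, K2CO3, MeOH, 0 °C → rt; product kept in pentane solution (volatile)
Reagents that add atoms: dimethyl (1-diazo-2-oxopropyl)phosphonate, CC(=O)C(=[N+]=[N-])P(=O)(OC)OC
Why: Ohira–Bestmann (Seyferth–Gilbert) homologation turns the non-enolisable aldehyde into the terminal alkyne through an alkylidene carbene 1,2-shift, and the isolated alkene is inert; no stereocentre is formed.

Step 2
Reactants: 2 3,3-dimethylhex-5-en-1-yne
Product: 4 methyl 4,4-dimethylhept-6-en-2-ynoate, via lithium acetylide 3 (not isolated)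
Conditions: n-BuLi, THF, −78 °C; then ClCO2Me, −78 → 0 °C
Reagents that add atoms: methyl chloroformate, COC(Cl)=O
Why: Deprotonation of the terminal alkyne and C-acylation of the lithium acetylide with a chloroformate is a standard ynoate synthesis; no stereocentre is formed.

Step 3
Reactants: 4 methyl 4,4-dimethylhept-6-en-2-ynoate
Product: 6 methyl 4,4-dimethyl-6-oxohex-2-ynoate, via ozonide 5 (not isolated)
Conditions: O3 (1.0 equiv), CH2Cl2, −78 °C; then Me2S, −78 °C → rt
Reagents that add atoms: ozone, [O-][O+]=O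
Why: Ozonolysis with reductive work-up should cleave the electron-rich terminal alkene much faster than the electron-poor, hindered alkyne of the ynoate; no stereocentre is formed.

Step 4
Reactants: 6 methyl 4,4-dimethyl-6-oxohex-2-ynoate
Product: 8 methyl (6R)-6-hydroxy-4,4-dimethyl-8-oxonon-2-ynoate, via enol ether adduct 7 (not isolated)
Conditions: 2-methoxypropene (excess), Ti(OiPr)4 (5 mol %), (S)-2-{[(3-bromo-5-tert-butyl-2-hydroxyphenyl)methylidene]amino}-2'-hydroxy-1,1'-binaphthyl (5 mol %), 3,5-di-tert-butylsalicylic acid (5 mol %), 2,6-di-tert-butyl-4-methylpyridine, 0 °C; then 1 M HCl, Et2O, 0 °C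
Reagents that add atoms: 2-methoxypropene, COC(C)=C; water, O
Why: Catalytic enantioselective ene-type (Mukaiyama-type) acetone aldol addition: the chiral titanium binaphthyl Schiff-base complex shields one face of the bound aldehyde and so sets C6, and mild acid hydrolysis of enol ether 7 frees the methyl ketone without touching the ynoate.

Step 5
Reactants: 8 methyl (6R)-6-hydroxy-4,4-dimethyl-8-oxonon-2-ynoate
Product: 10 (6R,7aR)-6-hydroxy-4,4,7a-trimethyl-5,6,7,7a-tetrahydro-1-benzofuran-2(4H)-one (isololiolide), via Z-hydroxy enoate 9 (not isolated)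
Conditions: SmI2 (2.5 equiv, 0.1 M in THF, added over 1 h), MeOH (10 equiv), THF, −78 → −20 °C, argon; aq. NaHCO3/Na2S2O3 work-up
Reagents that add atoms: none
Why: Divalent samarium, held by the C6 hydroxyl, reduces the ketone to a chelated ketyl whose carbon (a nucleophilic radical, reversed polarity) adds to the electrophilic β-carbon of the ynoate; a second electron gives a samarium allenoate that MeOH protonates at the α-carbon, and the trivalent samarium alkoxide then acylates on the neighbouring ester. The closest known reaction type is the SmI2 ketyl–alkynoate (ketyl–olefin) reductive cyclisation with lactone formation, run here with hydroxyl direction as in the chelation-controlled SmI2 reduction of β-hydroxy ketones. The carbocycle closes 6-exo-dig (C3a–C7a bond, helped by the gem-dimethyl group) and the furanone then closes 5-exo-trig by lactonisation (O1–C2 bond). The one new stereocentre, quaternary C7a, is controlled by the C6 carbinol: one samarium ion bridges the C6 oxygen and the ketyl oxygen, so both C–O bonds lie on the same face of the forming chair and C7a–O ends cis to C6–OH. The step needs ketyl formation ahead of ynoate reduction (secured by hydroxyl-assisted electron transfer to the ketone at −78 °C and slow addition of SmI2), exo rather than endo attack (secured by the polarisation of the ynoate), and the Z enoate for lactonisation (secured by the same samarium ion bridging the alkoxide and the allenoate oxygen during protonation).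

Step 6
Reactants: 10 (6R,7aR)-6-hydroxy-4,4,7a-trimethyl-5,6,7,7a-tetrahydro-1-benzofuran-2(4H)-one
Product: 12 (6R,7aR)-4,4,7a-trimethyl-2,4,5,6,7,7a-hexahydro-1-benzofuran-2,6-diyl diacetate (both C2 epimers), via lactol 11 (not isolated)
Conditions: i-Bu2AlH (2.3 equiv), CH2Cl2, −78 °C; then pyridine, DMAP, Ac2O, −78 → 0 °C
Reagents that add atoms: acetic anhydride, CC(=O)OC(C)=O
Why: Reductive acetylation: i-Bu2AlH adds 1,2 to the butenolide carbonyl at −78 °C and the aluminium lactolate (and the C6 aluminium alkoxide) is acetylated in the flask before it can open or over-reduce; C2 is left as a mixture because it becomes planar in step 10.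

Step 7
Reactants: 13 but-2-yn-1-ol
Product: 14 tert-butyl(but-2-yn-1-yloxy)diphenylsilane
Conditions: t-BuPh2SiCl, imidazole, DMF, rt
Reagents that add atoms: tert-butyl(chloro)diphenylsilane, CC(C)(C)[Si](Cl)(c1ccccc1)c1ccccc1
Why: Imidazole-promoted silylation of the primary alcohol gives an ether that should survive the copper boryl species, KHF2 and BF3·OEt2 at low temperature.

Step 8
Reactants: 14 tert-butyl(but-2-yn-1-yloxy)diphenylsilane
Product: 15 tert-butyl{[(2Z)-3-(4,4,5,5-tetramethyl-1,3,2-dioxaborolan-2-yl)but-2-en-1-yl]oxy}diphenylsilane (boron trans to the CH2O group)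
Conditions: B2pin2 (1.1 equiv), CuCl (5 mol %), PCy3 (6 mol %), NaOtBu (10 mol %), MeOH (2 equiv), toluene, rt
Reagents that add atoms: bis(pinacolato)diboron, CC1(C)OB(OC1(C)C)B1OC(C)(C)C(C)(C)O1
Why: Copper-catalysed formal hydroboration: syn borylcupration places copper next to the inductively withdrawing CH2O group and boron on the methyl-bearing carbon, and protonation by MeOH leaves H and boron cis, which fixes the geometry of the trisubstituted side-chain double bond.

Step 9
Reactants: 15 tert-butyl{[(2Z)-3-(4,4,5,5-tetramethyl-1,3,2-dioxaborolan-2-yl)but-2-en-1-yl]oxy}diphenylsilane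
Product: 16 potassium {(2Z)-4-[(tert-butyldiphenylsilyl)oxy]but-2-en-2-yl}trifluoroborate
Conditions: KHF2 (aq., 4.5 M), MeOH, rt
Reagents that add atoms: potassium hydrogen difluoride, [K+].F.[F-]
Why: KHF2 exchanges the pinacol ester for the trifluoroborate with retention of alkene geometry and gives a stable, more nucleophilic alkenyl donor.

Step 10
Reactants: 12 (6R,7aR)-4,4,7a-trimethyl-2,4,5,6,7,7a-hexahydro-1-benzofuran-2,6-diyl diacetate; 16 potassium {(2Z)-4-[(tert-butyldiphenylsilyl)oxy]but-2-en-2-yl}trifluoroborate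
Product: 18 (2R,6R,7aR)-2-{(2E)-4-[(tert-butyldiphenylsilyl)oxy]but-2-en-2-yl}-4,4,7a-trimethyl-2,4,5,6,7,7a-hexahydro-1-benzofuran-6-yl acetate, via oxocarbenium ion 17 (not isolated)
Conditions: BF3·OEt2 (2.0 equiv), CH2Cl2–MeCN, −40 → 0 °C, short reaction time; Et3N then aq. NaHCO3 quench
Reagents that add atoms: none
Why: BF3 ionises the anomeric acetate to the planar allylic oxocarbenium ion 17 and the alkenyl group migrates from boron with retention of its geometry (oxocarbenium C-alkenylation with an organotrifluoroborate); C2 is set by attack anti to the angular C7a methyl, which shares its face with the axial C4 methyl, and the other allylic terminus C3a is blocked because it is fully substituted.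

Step 11
Reactants: 18 (2R,6R,7aR)-2-{(2E)-4-[(tert-butyldiphenylsilyl)oxy]but-2-en-2-yl}-4,4,7a-trimethyl-2,4,5,6,7,7a-hexahydro-1-benzofuran-6-yl acetate
Product: 19 (2R,6R,7aR)-2-[(2E)-4-hydroxybut-2-en-2-yl]-4,4,7a-trimethyl-2,4,5,6,7,7a-hexahydro-1-benzofuran-6-yl acetate
Conditions: Bu4NF (1.2 equiv), AcOH (1.2 equiv), THF, 0 °C → rt
Reagents that add atoms: none
Why: Fluoride cleaves the silyl ether, and buffering with AcOH should keep the acetate and the bis-allylic ether intact; no stereocentre is touched.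

Step 12
Reactants: 19 (2R,6R,7aR)-2-[(2E)-4-hydroxybut-2-en-2-yl]-4,4,7a-trimethyl-2,4,5,6,7,7a-hexahydro-1-benzofuran-6-yl acetate
Product: 20 (2R,6R,7aR)-2-[(2E)-4-bromobut-2-en-2-yl]-4,4,7a-trimethyl-2,4,5,6,7,7a-hexahydro-1-benzofuran-6-yl acetate
Conditions: CBr4, PPh3, 2,6-lutidine, CH2Cl2, −20 °C
Reagents that add atoms: carbon tetrabromide, BrC(Br)(Br)Br
Why: Appel bromination converts the primary allylic alcohol under neutral, buffered conditions and avoids the acid that would ionise the C2–O1 bond and scramble C2.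

Step 13
Reactants: 20 (2R,6R,7aR)-2-[(2E)-4-bromobut-2-en-2-yl]-4,4,7a-trimethyl-2,4,5,6,7,7a-hexahydro-1-benzofuran-6-yl acetate
Product: 21 {(2E)-3-[(2R,6R,7aR)-6-acetoxy-4,4,7a-trimethyl-2,4,5,6,7,7a-hexahydro-1-benzofuran-2-yl]but-2-en-1-yl}triphenylphosphonium bromide
Conditions: PPh3, toluene, rt, dark
Reagents that add atoms: triphenylphosphine, c1ccc(cc1)P(c1ccccc1)c1ccccc1
Why: SN2 quaternisation of the primary allylic bromide by PPh3 gives the Wittig salt without acid.

Step 14
Reactants: 22 ethyl (2E)-2-methylbut-2-enoate (ethyl tiglate)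
Product: 23 ethyl (2E)-4-bromo-2-methylbut-2-enoate
Conditions: N-bromosuccinimide, AIBN (cat.), PhCF3, reflux
Reagents that add atoms: N-bromosuccinimide, BrN1C(=O)CCC1=O
Why: Wohl–Ziegler bromination at the γ-methyl group through the allylic radical of the E enoate, with the E geometry retained.

Step 15
Reactants: 23 ethyl (2E)-4-bromo-2-methylbut-2-enoate
Product: 24 ethyl (2E)-4-(diethoxyphosphoryl)-2-methylbut-2-enoate
Conditions: P(OEt)3, neat, 120 °C, distilling off EtBr
Reagents that add atoms: triethyl phosphite, CCOP(OCC)OCC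
Why: Michaelis–Arbuzov reaction of the primary allylic bromide gives the vinylogous phosphonoacetate.

Step 16
Reactants: 24 ethyl (2E)-4-(diethoxyphosphoryl)-2-methylbut-2-enoate; 25 (2E,4E,6E)-2,7-dimethylocta-2,4,6-trienedial (3 equiv)
Product: 26 ethyl (2E,4E,6E,8E,10E)-2,6,11-trimethyl-12-oxododeca-2,4,6,8,10-pentaenoate
Conditions: NaH, THF, 0 °C; anion of 24 added slowly to 25, 0 °C → rt, dark
Reagents that add atoms: none
Why: Horner–Wadsworth–Emmons olefination through the α-carbon of the phosphonate anion gives the E double bond, and the excess of the symmetrical dialdehyde 25 should limit the reaction to one aldehyde group.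

Step 17
Reactants: 21 {(2E)-3-[(2R,6R,7aR)-6-acetoxy-4,4,7a-trimethyl-2,4,5,6,7,7a-hexahydro-1-benzofuran-2-yl]but-2-en-1-yl}triphenylphosphonium bromide; 26 ethyl (2E,4E,6E,8E,10E)-2,6,11-trimethyl-12-oxododeca-2,4,6,8,10-pentaenoate
Product: 28 ethyl (3R,5R,8R)-3-acetoxy-5,8-epoxy-5,8-dihydro-8'-apo-β-caroten-8'-oate (all-E), via ylide 27 (not isolated)
Conditions: NaN(SiMe3)2 (1.0 equiv), THF, −78 °C; then 26, −78 → 0 °C; then EtOAc, 60 °C, 1 h, dark (Z → E)
Reagents that add atoms: none
Why: Wittig olefination of the polyenal with the allylic ylide 27 forms the C11=C12 bond; the semi-stabilised ylide should give an E/Z mixture at the new bond that equilibrates to the all-E polyene on warming, and the cold, acid-free conditions leave C2 and both esters untouched.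

Step 18
Reactants: 28 ethyl (3R,5R,8R)-3-acetoxy-5,8-epoxy-5,8-dihydro-8'-apo-β-caroten-8'-oate
Product: 29 (3R,5R,8R)-5,8-epoxy-5,8-dihydro-8'-apo-β-carotene-3,8'-diol
Conditions: i-Bu2AlH (5 equiv), CH2Cl2, −78 °C; aq. sodium potassium tartrate work-up
Reagents that add atoms: none
Why: i-Bu2AlH reduces the conjugated ethyl ester to the allylic alcohol and cleaves the acetate in the same operation at −78 °C, without acid.

Step 19
Reactants: 29 (3R,5R,8R)-5,8-epoxy-5,8-dihydro-8'-apo-β-carotene-3,8'-diol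
Product: 30 (3R,5R,8R)-5,8-epoxy-3-hydroxy-5,8-dihydro-8'-apo-β-caroten-8'-al (target)
Conditions: MnO2 (activated, excess), CH2Cl2, rt, dark
Reagents that add atoms: none
Why: MnO2 oxidises only the allylic (polyenylic) primary alcohol to the aldehyde and leaves the secondary C3 alcohol; the neutral conditions should not scramble C8.

**Compound list**
1 | 2,2-dimethylpent-4-enal | O=CC(C)(C)CC=C | starting material
2 | 3,3-dimethylhex-5-en-1-yne | C#CC(C)(C)CC=C | intermediate
3 | (3,3-dimethylhex-5-en-1-yn-1-yl)lithium | [Li]C#CC(C)(C)CC=C | intermediate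
4 | methyl 4,4-dimethylhept-6-en-2-ynoate | COC(=O)C#CC(C)(C)CC=C | intermediate
5 | methyl 4,4-dimethyl-5-(1,2,4-trioxolan-3-yl)pent-2-ynoate (racemic at the ozonide carbon) | COC(=O)C#CC(C)(C)CC1OOCO1 | intermediate
6 | methyl 4,4-dimethyl-6-oxohex-2-ynoate | COC(=O)C#CC(C)(C)CC=O | intermediate
7 | methyl (6R)-6-hydroxy-8-methoxy-4,4-dimethylnon-8-en-2-ynoate | COC(=O)C#CC(C)(C)C[C@@H](O)CC(=C)OC | intermediate
8 | methyl (6R)-6-hydroxy-4,4-dimethyl-8-oxonon-2-ynoate | COC(=O)C#CC(C)(C)C[C@@H](O)CC(C)=O | intermediate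
9 | methyl (2Z)-[(2R,4R)-2,4-dihydroxy-2,6,6-trimethylcyclohexylidene]acetate (samarium alkoxide in the flask) | COC(=O)/C=C1/C(C)(C)C[C@@H](O)C[C@@]1(C)O | intermediate
10 | (6R,7aR)-6-hydroxy-4,4,7a-trimethyl-5,6,7,7a-tetrahydro-1-benzofuran-2(4H)-one (isololiolide) | O=C1C=C2C(C)(C)C[C@@H](O)C[C@@]2(C)O1 | intermediate
11 | (6R,7aR)-4,4,7a-trimethyl-2,4,5,6,7,7a-hexahydro-1-benzofuran-2,6-diol (both C2 epimers; aluminium alkoxide in the flask) | OC1C=C2C(C)(C)C[C@@H](O)C[C@@]2(C)O1 | intermediate
12 | (6R,7aR)-4,4,7a-trimethyl-2,4,5,6,7,7a-hexahydro-1-benzofuran-2,6-diyl diacetate (both C2 epimers) | CC(=O)OC1C=C2C(C)(C)C[C@@H](OC(C)=O)C[C@@]2(C)O1 | intermediate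
13 | but-2-yn-1-ol | CC#CCO | starting material
14 | tert-butyl(but-2-yn-1-yloxy)diphenylsilane | CC#CCO[Si](c1ccccc1)(c1ccccc1)C(C)(C)C | intermediate
15 | tert-butyl{[(2Z)-3-(4,4,5,5-tetramethyl-1,3,2-dioxaborolan-2-yl)but-2-en-1-yl]oxy}diphenylsilane | C/C(B1OC(C)(C)C(C)(C)O1)=C\CO[Si](c1ccccc1)(c1ccccc1)C(C)(C)C | intermediate
16 | potassium {(2Z)-4-[(tert-butyldiphenylsilyl)oxy]but-2-en-2-yl}trifluoroborate | [K+].C/C(=C\CO[Si](c1ccccc1)(c1ccccc1)C(C)(C)C)[B-](F)(F)F | intermediate
17 | (6R,7aR)-6-acetoxy-4,4,7a-trimethyl-5,6,7,7a-tetrahydro-4H-1-benzofuran-1-ium (allylic oxocarbenium ion) | C=1C=C2C(C)(C)C[C@@H](OC(C)=O)C[C@@]2(C)[O+]=1 | intermediate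
18 | (2R,6R,7aR)-2-{(2E)-4-[(tert-butyldiphenylsilyl)oxy]but-2-en-2-yl}-4,4,7a-trimethyl-2,4,5,6,7,7a-hexahydro-1-benzofuran-6-yl acetate | CC(C)(C)[Si](c1ccccc1)(c1ccccc1)OC/C=C(\C)[C@H]1C=C2C(C)(C)C[C@@H](OC(C)=O)C[C@@]2(C)O1 | intermediate
19 | (2R,6R,7aR)-2-[(2E)-4-hydroxybut-2-en-2-yl]-4,4,7a-trimethyl-2,4,5,6,7,7a-hexahydro-1-benzofuran-6-yl acetate | OC/C=C(\C)[C@H]1C=C2C(C)(C)C[C@@H](OC(C)=O)C[C@@]2(C)O1 | intermediate
20 | (2R,6R,7aR)-2-[(2E)-4-bromobut-2-en-2-yl]-4,4,7a-trimethyl-2,4,5,6,7,7a-hexahydro-1-benzofuran-6-yl acetate | BrC/C=C(\C)[C@H]1C=C2C(C)(C)C[C@@H](OC(C)=O)C[C@@]2(C)O1 | intermediate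
21 | {(2E)-3-[(2R,6R,7aR)-6-acetoxy-4,4,7a-trimethyl-2,4,5,6,7,7a-hexahydro-1-benzofuran-2-yl]but-2-en-1-yl}triphenylphosphonium bromide | [Br-].c1ccc(cc1)[P+](c1ccccc1)(c1ccccc1)C/C=C(\C)[C@H]1C=C2C(C)(C)C[C@@H](OC(C)=O)C[C@@]2(C)O1 | intermediate
22 | ethyl (2E)-2-methylbut-2-enoate (ethyl tiglate) | CCOC(=O)/C(C)=C/C | starting material
23 | ethyl (2E)-4-bromo-2-methylbut-2-enoate | CCOC(=O)/C(C)=C/CBr | intermediate
24 | ethyl (2E)-4-(diethoxyphosphoryl)-2-methylbut-2-enoate | CCOC(=O)/C(C)=C/CP(=O)(OCC)OCC | intermediate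
25 | (2E,4E,6E)-2,7-dimethylocta-2,4,6-trienedial | O=C/C(C)=C/C=C/C=C(C)/C=O | starting material
26 | ethyl (2E,4E,6E,8E,10E)-2,6,11-trimethyl-12-oxododeca-2,4,6,8,10-pentaenoate | C\C(C(=O)OCC)=C/C=C/C(C)=C/C=C/C=C(C)/C=O | intermediate
27 | {(2E)-3-[(2R,6R,7aR)-6-acetoxy-4,4,7a-trimethyl-2,4,5,6,7,7a-hexahydro-1-benzofuran-2-yl]but-2-en-1-ylidene}triphenylphosphorane | c1ccc(cc1)P(c1ccccc1)(c1ccccc1)=C/C=C(\C)[C@H]1C=C2C(C)(C)C[C@@H](OC(C)=O)C[C@@]2(C)O1 | intermediate
28 | ethyl (3R,5R,8R)-3-acetoxy-5,8-epoxy-5,8-dihydro-8'-apo-β-caroten-8'-oate (all-E) | C\C(C(=O)OCC)=C/C=C/C(C)=C/C=C/C=C(C)/C=C/C=C(\C)[C@H]1C=C2C(C)(C)C[C@@H](OC(C)=O)C[C@@]2(C)O1 | intermediate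
29 | (3R,5R,8R)-5,8-epoxy-5,8-dihydro-8'-apo-β-carotene-3,8'-diol (all-E) | C\C(CO)=C/C=C/C(C)=C/C=C/C=C(C)/C=C/C=C(\C)[C@H]1C=C2C(C)(C)C[C@@H](O)C[C@@]2(C)O1 | intermediate
30 | (3R,5R,8R)-5,8-epoxy-3-hydroxy-5,8-dihydro-8'-apo-β-caroten-8'-al; (2E,4E,6E,8E,10E,12E,14E)-15-[(2R,6R,7aR)-6-hydroxy-4,4,7a-trimethyl-2,4,5,6,7,7a-hexahydro-1-benzofuran-2-yl]-2,6,11-trimethylhexadeca-2,4,6,8,10,12,14-heptaenal | C\C(C=O)=C/C=C/C(C)=C/C=C/C=C(C)/C=C/C=C(\C)[C@H]1C=C2C(C)(C)C[C@@H](O)C[C@@]2(C)O1 | target

**Step count and risks**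
Total step count: 19. Longest linear sequence: 13 steps (steps 1–6, 10–13, 17–19); steps 7–9 and 14–16 are side branches.

The three steps most likely to fail:

Step 5 (key step). The samarium allenoate may be protonated to the E enoate, which cannot lactonise. The ketyl may also cyclise without the samarium bridge and give the C7a epimer, or the ketone may simply be reduced before it cyclises. Fallback, a polar instead of a radical union, setting out from 8 and returning at 10: hydroiodination of the ynoate (NaI, AcOH, 70 °C) should give methyl (2Z,6R)-6-hydroxy-3-iodo-4,4-dimethyl-8-oxonon-2-enoate F1, with iodine cis to the ester. An intramolecular Nozaki–Hiyama–Kishi reaction (CrCl2, NiCl2 cat., DMF–THF, rt) then adds the alkenyl–chromium bond to the ketone. The ester is already fixed cis to the new chromium alkoxide, so lactonisation to 10 follows in the same flask.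

Step 10. Facial discrimination at the planar oxocarbenium ion may be weak or may run toward the methyl-bearing face, and the bis-allylic ether product may re-ionise under BF3 and erode C2. Fallback, which reverses the order in which carbon and hydrogen are brought to C2, setting out from 10 (and 14) and returning at 18: hydrozirconation of 14 (Cp2Zr(H)Cl, THF) and iodinolysis (I2) give tert-butyl{[(2E)-3-iodobut-2-en-1-yl]oxy}diphenylsilane F2. Halogen–lithium exchange (t-BuLi, Et2O, −78 °C) gives {(2Z)-4-[(tert-butyldiphenylsilyl)oxy]but-2-en-2-yl}lithium F3, which adds (2.2 equiv) to the lactone carbonyl of 10 to give the hemiketal (6R,7aR)-2-{(2E)-4-[(tert-butyldiphenylsilyl)oxy]but-2-en-2-yl}-4,4,7a-trimethyl-2,4,5,6,7,7a-hexahydro-1-benzofuran-2,6-diol F4. Ionic reduction (Et3SiH, BF3·OEt2, CH2Cl2, −78 °C) then places hydride, instead of carbon, on the face the ring prefers and gives (2R,6R,7aR)-2-{(2E)-4-[(tert-butyldiphenylsilyl)oxy]but-2-en-2-yl}-4,4,7a-trimethyl-2,4,5,6,7,7a-hexahydro-1-benzofuran-6-ol F5. Acetylation (Ac2O, pyridine) returns to 18. This helps only if the face preference is reversed; if it is merely weak, a matched chiral diol or Brønsted acid catalyst for the boron transfer in step 10 would be tried first.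

Step 4. The enantioselectivity may be insufficient, the titanium catalyst may be inhibited by the ynoate, and the aldol may dehydrate during hydrolysis of the enol ether. Fallback, a stoichiometric chiral reagent and a masked ketone, setting out from 6 and returning at 8: asymmetric methallylboration with (−)-B-methallyldiisopinocampheylborane (from (+)-α-pinene; (−)-Ipc2BOMe, methallylmagnesium chloride, Et2O, −78 °C; ethanolamine work-up) should give methyl (6S)-6-hydroxy-4,4,8-trimethylnon-8-en-2-ynoate F6. Its spatial arrangement is that of 8; only the descriptor changes, by priority. Ozonolysis of the 1,1-disubstituted alkene (O3, CH2Cl2, −78 °C; Me2S) then returns to 8.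

Further compounds
F1 | step 5 | methyl (2Z,6R)-6-hydroxy-3-iodo-4,4-dimethyl-8-oxonon-2-enoate | COC(=O)/C=C(\I)C(C)(C)C[C@@H](O)CC(C)=O
F2 | step 10 | tert-butyl{[(2E)-3-iodobut-2-en-1-yl]oxy}diphenylsilane | C/C(I)=C\CO[Si](c1ccccc1)(c1ccccc1)C(C)(C)C
F3 | step 10 | {(2Z)-4-[(tert-butyldiphenylsilyl)oxy]but-2-en-2-yl}lithium | C/C([Li])=C\CO[Si](c1ccccc1)(c1ccccc1)C(C)(C)C
F4 | step 10 | (6R,7aR)-2-{(2E)-4-[(tert-butyldiphenylsilyl)oxy]but-2-en-2-yl}-4,4,7a-trimethyl-2,4,5,6,7,7a-hexahydro-1-benzofuran-2,6-diol (both C2 epimers) | CC(C)(C)[Si](c1ccccc1)(c1ccccc1)OC/C=C(\C)C1(O)C=C2C(C)(C)C[C@@H](O)C[C@@]2(C)O1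
F5 | step 10 | (2R,6R,7aR)-2-{(2E)-4-[(tert-butyldiphenylsilyl)oxy]but-2-en-2-yl}-4,4,7a-trimethyl-2,4,5,6,7,7a-hexahydro-1-benzofuran-6-ol | CC(C)(C)[Si](c1ccccc1)(c1ccccc1)OC/C=C(\C)[C@H]1C=C2C(C)(C)C[C@@H](O)C[C@@]2(C)O1
F6 | step 4 | methyl (6S)-6-hydroxy-4,4,8-trimethylnon-8-en-2-ynoate | COC(=O)C#CC(C)(C)C[C@@H](O)CC(C)=C
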